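**Plan**

- The retrosynthesis first cuts the five O–benzyl bonds that mask the hydroxyls, then the two aryl C–O bonds C6–OMe and C8–OMe (back to C6–Br and C8–Br), and last the two C–Br bonds, which leads to quercetin.
- The enabling feature is that C6 and C8 are the only C–H positions of the phloroglucinol-type A ring. Each lies ortho/para to O5, O7 and the ring oxygen O1, so they are the most nucleophilic carbons of the flavonol, and bromine marks exactly the two carbons that carry methoxy groups in the target.
- In the forward direction no ring is built: the A/C/B skeleton comes intact from quercetin. The order is dibromination, perbenzylation, double copper-mediated exchange of Br for OMe, then hydrogenolysis.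
- Because every other oxygen is a benzyl ether during the exchange, the two new ethers are the only methyl ethers and no selective methylation is needed.
- Stereochemistry: the target has no stereocentre, axis or stereogenic double bond, so nothing has to be controlled.

Key step: step 3

Remark on the chemistry: the target is achiral, so "single enantiomer" is taken to mean the single constitution given by the SMILES.

**Route**

Step 1
Reactants: 1 quercetin
Product: 2 6,8-dibromoquercetin (6,8-dibromo-2-(3,4-dihydroxyphenyl)-3,5,7-trihydroxy-4H-chromen-4-one)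
Conditions: Br2 (2.1 equiv), AcOH, 20–35 °C; then H2O, filtration
Reagents that add atoms: bromine, BrBr
Why: Electrophilic aromatic bromination should go to the two A-ring CH carbons, each activated by three ortho/para oxygen donors, in preference to the catechol ring that sits on the electron-poor pyranone, and acetic acid offers no nucleophile that could add across C2=C3.

Step 2
Reactants: 2 6,8-dibromoquercetin; 3 benzyl bromide
Product: 4 3,5,7-tris(benzyloxy)-2-[3,4-bis(benzyloxy)phenyl]-6,8-dibromo-4H-chromen-4-one
Conditions: BnBr (7 equiv), K2CO3 (8 equiv), DMF, 80 °C, Ar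
Reagents that add atoms: benzyl bromide, BrCc1ccccc1
Why: Williamson etherification of all five phenoxide/enolate oxygens should reach completion with excess benzyl bromide in hot DMF, the chelated 5-OH reacting last, while the bromines at C6 and C8 block the C-benzylation that otherwise competes on a phloroglucinol ring.

Step 3
Reactants: 4 3,5,7-tris(benzyloxy)-2-[3,4-bis(benzyloxy)phenyl]-6,8-dibromo-4H-chromen-4-one; 5 sodium methoxide
Product: 6 3,5,7-tris(benzyloxy)-2-[3,4-bis(benzyloxy)phenyl]-6,8-dimethoxy-4H-chromen-4-one
Conditions: NaOMe (8 equiv, conc. solution in MeOH), CuBr (0.4 equiv, catalyst), anhydrous DMF, 110 °C, Ar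
Reagents that add atoms: sodium methoxide, C[O-].[Na+]
Why: Sodium methoxide and CuBr generate a copper(I) methoxide/cuprate that inserts into each aryl C–Br bond (oxidative addition to an aryl–Cu(III) methoxide) and then forms the C6–O and C8–O bonds by reductive elimination, the copper being returned to the cycle by further methoxide. The closest known reaction is the Ullmann-type copper-mediated methoxylation of 6- and 8-bromoflavones and other polyalkoxy bromoarenes with NaOMe/CuBr in DMF–MeOH. No ring is closed and no stereocenter is created. The step needs chemoselectivity for substitution over hydrodebromination at two di-ortho-substituted carbons, and over methoxide attack on the pyranone (addition at C2 followed by retro-Claisen cleavage) or on the benzyl ethers. The substrate secures this because every hydroxyl is capped, so no phenoxide deactivates the ring or sequesters copper, the flanking benzyloxy oxygens can hold copper next to each C–Br bond, and the C–Br bonds are the only sites that can acquire a methyl ether; a concentrated, water-free methoxide medium with little free methanol should suppress the reductive pathway, and in the absence of water methoxide addition at C2 can revert instead of leading to cleavage.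

Step 4
Reactants: 6 3,5,7-tris(benzyloxy)-2-[3,4-bis(benzyloxy)phenyl]-6,8-dimethoxy-4H-chromen-4-one
Product: 7 3,5,7,3',4'-pentahydroxy-6,8-dimethoxyflavone (2-(3,4-dihydroxyphenyl)-3,5,7-trihydroxy-6,8-dimethoxy-4H-chromen-4-one)
Conditions: H2 (1 atm), 10% Pd/C, THF–MeOH (1:1), rt; filtration under Ar
Reagents that add atoms: none
Why: Heterogeneous hydrogenolysis of aryl benzyl ethers should cleave all five O–CH2Ph bonds at room temperature and 1 atm, conditions under which the aryl methyl ethers and the fully substituted C2=C3 bond of a flavonol are known to persist.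

**Compound list**

1 | quercetin | O=c1c(O)c(-c2ccc(O)c(O)c2)oc2cc(O)cc(O)c12 | starting material
2 | 6,8-dibromoquercetin (6,8-dibromo-2-(3,4-dihydroxyphenyl)-3,5,7-trihydroxy-4H-chromen-4-one) | O=c1c(O)c(-c2ccc(O)c(O)c2)oc2c(Br)c(O)c(Br)c(O)c12 | intermediate
3 | benzyl bromide | BrCc1ccccc1 | starting material
4 | 3,5,7-tris(benzyloxy)-2-[3,4-bis(benzyloxy)phenyl]-6,8-dibromo-4H-chromen-4-one | O=c1c(OCc2ccccc2)c(-c2ccc(OCc3ccccc3)c(OCc3ccccc3)c2)oc2c(Br)c(OCc3ccccc3)c(Br)c(OCc3ccccc3)c12 | intermediate
5 | sodium methoxide | C[O-].[Na+] | starting material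
6 | 3,5,7-tris(benzyloxy)-2-[3,4-bis(benzyloxy)phenyl]-6,8-dimethoxy-4H-chromen-4-one | COc1c(OCc2ccccc2)c(OC)c2oc(-c3ccc(OCc4ccccc4)c(OCc4ccccc4)c3)c(OCc3ccccc3)c(=O)c2c1OCc1ccccc1 | intermediate
7 | 3,5,7,3',4'-pentahydroxy-6,8-dimethoxyflavone | COc1c(O)c(OC)c2oc(-c3ccc(O)c(O)c3)c(O)c(=O)c2c1O | target

**Step count and risks**

Total step count: 4. Longest linear sequence: 4 steps (1 → 2 → 4 → 6 → 7).

Steps most likely to fail, riskiest first:

Step 3. Loss of bromine by reduction may outrun C–O bond formation at one or both of the crowded carbons, and hot methoxide may open the pyranone at C2 and cleave it irreversibly. The fallback sets out from 4 and forms the same two C–O bonds without hot methoxide. Palladium-catalysed Miyaura borylation (B2pin2, Pd(OAc)2/SPhos, KOAc, dioxane, 90 °C) should give 3,5,7-tris(benzyloxy)-2-[3,4-bis(benzyloxy)phenyl]-6,8-bis(4,4,5,5-tetramethyl-1,3,2-dioxaborolan-2-yl)-4H-chromen-4-one F1. This is oxidised without delay (H2O2, pH 7 buffer, THF–H2O, 0 °C to rt) to 3,5,7-tris(benzyloxy)-2-[3,4-bis(benzyloxy)phenyl]-6,8-dihydroxy-4H-chromen-4-one F2. Its two new phenols are the only free hydroxyls, so methylation with iodomethane and K2CO3 in acetone needs no selectivity and returns to the route at 6.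

Step 2. Alkylation may stall at the 5-OH, which is hydrogen-bonded to the C4 carbonyl and flanked by the C6 bromine, leaving mixtures of partial ethers. The fallback sets out from 2 and leaves this hydroxyl free on purpose. Benzyl bromide (4.4 equiv) and K2CO3 in DMF at room temperature should give 3,7-bis(benzyloxy)-2-[3,4-bis(benzyloxy)phenyl]-6,8-dibromo-5-hydroxy-4H-chromen-4-one F3. The copper methoxylation is then run on its chelated sodium 5-phenoxide (NaOMe in larger excess, stoichiometric CuBr, DMF, 110 °C) to give 3,7-bis(benzyloxy)-2-[3,4-bis(benzyloxy)phenyl]-5-hydroxy-6,8-dimethoxy-4H-chromen-4-one F4. Because C6 and C8 carry the same substituent, a base-induced ring opening and reclosure through the 5-oxygen would lead to the same compound. Hydrogenolysis of the four benzyl ethers (H2, Pd/C) returns to the route at 7.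

Step 1. Bromine may oxidise the free catechol or the 3-hydroxypyranone, or bromination may stop short or run on into the B ring, giving poorly soluble polyphenol mixtures that are hard to purify. The fallback sets out from 1 and reverses the order of the first two operations. Exhaustive benzylation (benzyl bromide, K2CO3, DMF, 80 °C) should give 3,5,7-tris(benzyloxy)-2-[3,4-bis(benzyloxy)phenyl]-4H-chromen-4-one F5, which is soluble and no longer oxidisable. N-bromosuccinimide (2.2 equiv, DMF, 0 °C to rt) should then brominate C6 and C8, still the only carbons ortho/para to three oxygen donors, and return to the route at 4.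

**Further compounds**

F1 | step 3 | 3,5,7-tris(benzyloxy)-2-[3,4-bis(benzyloxy)phenyl]-6,8-bis(4,4,5,5-tetramethyl-1,3,2-dioxaborolan-2-yl)-4H-chromen-4-one | O=c1c(OCc2ccccc2)c(-c2ccc(OCc3ccccc3)c(OCc3ccccc3)c2)oc2c(B3OC(C)(C)C(C)(C)O3)c(OCc3ccccc3)c(B3OC(C)(C)C(C)(C)O3)c(OCc3ccccc3)c12
F2 | step 3 | 3,5,7-tris(benzyloxy)-2-[3,4-bis(benzyloxy)phenyl]-6,8-dihydroxy-4H-chromen-4-one | O=c1c(OCc2ccccc2)c(-c2ccc(OCc3ccccc3)c(OCc3ccccc3)c2)oc2c(O)c(OCc3ccccc3)c(O)c(OCc3ccccc3)c12
F3 | step 2 | 3,7-bis(benzyloxy)-2-[3,4-bis(benzyloxy)phenyl]-6,8-dibromo-5-hydroxy-4H-chromen-4-one | O=c1c(OCc2ccccc2)c(-c2ccc(OCc3ccccc3)c(OCc3ccccc3)c2)oc2c(Br)c(OCc3ccccc3)c(Br)c(O)c12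
F4 | step 2 | 3,7-bis(benzyloxy)-2-[3,4-bis(benzyloxy)phenyl]-5-hydroxy-6,8-dimethoxy-4H-chromen-4-one | COc1c(OCc2ccccc2)c(OC)c2oc(-c3ccc(OCc4ccccc4)c(OCc4ccccc4)c3)c(OCc3ccccc3)c(=O)c2c1O
F5 | step 1 | 3,5,7-tris(benzyloxy)-2-[3,4-bis(benzyloxy)phenyl]-4H-chromen-4-one | O=c1c(OCc2ccccc2)c(-c2ccc(OCc3ccccc3)c(OCc3ccccc3)c2)oc2cc(OCc3ccccc3)cc(OCc3ccccc3)c12
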